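A first-order one-step world has one time constant, and its reactant decays along a single exponential towards its end.

| flask | starting complex | incoming ligand | scavenger | remark | time |
|---|---|---|---|---|---|
| alder | 0.40 M | 1.1 equiv | 0.80 equiv | run made earlier |  |
| flask | 0.20 M | 1.10 equiv | 0.800 equiv |  | 12 h |

The flask halves the concentration of the alder run at the same charges, so the first question is whether the alder run stopped on time or on count.

alder run (percent of the starting complex charged)

| time / h | starting complex / % | complex with one exchanged / % |
|---|---|---|
| 0.667 | 38.3 | 22.7 |
| 1.33 | 40.6 | 13.1 |
| 2.00 | 41.6 | 12.1 |
| 2.50 | 39.9 | 10.6 |

(readings scatter by 0.5 percentage points)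

- for leaving ligand the idle adduct is counted in
- reactions considered so far: complex with one exchanged + incoming ligand <-> leaving ligand + complex with two exchanged; leaving ligand + complex with one exchanged -> side product; leaving ligand + incoming ligand <-> idle adduct; scavenger + leaving ligand -> scavenged by-product; complex with one exchanged -> over-reaction product; starting complex + incoming ligand <-> leaving ligand + complex with one exchanged
- the earlier runs do not show how much of incoming ligand is bound; that part of a forecast is a guess
- no earlier run changes the charge of incoming ligand; that part of a forecast is a guess
- no earlier run changes the charge of scavenger; that part of a forecast is a guess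

The starting complex reads 38.3% at 0.667 h and 39.9% at 2.50 h, so it shows no decay across these readings, while the complex with one exchanged falls from 22.7% to 10.6%. The stop is therefore read as a count. A complex at one exchange has taken one incoming ligand, and the rest of the reacted complex is taken as holding two. If the charge is taken as used up, the reacted fraction is the charge plus the fraction at one exchange, divided by two. With 1.10 equiv and the last alder reading this gives 60.3%, the ligand-count conversion, and the formula has no concentration term. Counted so, that alder reading puts unused incoming ligand at 0.400% of the starting complex charged, a figure that carries the scatter of the readings. The earlier runs do not show how much incoming ligand is bound, so the free share stays a guess.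

* part of the starting complex that has reacted at 12 h
* share of the unused incoming ligand that is free and not bound as idle adduct, at 12 h

The forecast, higher than this reckoning, gives 64% and 45%, holding that “Halving the concentration leaves the exchange equilibria unchanged”.

The flask gives 61.9% reacted and 74.1% free.

    complex with one exchanged + incoming ligand ⇌ leaving ligand + complex with two exchanged (K = 16.0, k = 0.00784 M⁻¹ s⁻¹)
    leaving ligand + complex with one exchanged → side product (k = 5.35 × 10⁻⁴ M⁻¹ s⁻¹)
    leaving ligand + incoming ligand ⇌ idle adduct, settled at all times (K = 12.0 M⁻¹)
    scavenger + leaving ligand → scavenged by-product (k = 0.231 M⁻¹ s⁻¹)
    complex with one exchanged → over-reaction product (k = 4.13 × 10⁻⁷ s⁻¹)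
    starting complex + incoming ligand ⇌ leaving ligand + complex with one exchanged (K = 1.00, k = 0.0122 M⁻¹ s⁻¹)

At 12.0 h the flask holds side product at 9.08%, a form the count left out, and the reacted part of the flask stands 1.6 percentage points above 60.3%. In the neighbour flask with 0.280 equiv, incoming ligand is the limiting reagent, down to 0% at 12.0 h, and the complex with one exchanged stands at 22.7%, so the same count gives 25.4% against a simulated 25.6%.

(The data come from a simulation with constants of no real substance; noise was put on by code.)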